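**Retrosynthetic overview**
- Feature: in ring C the C2–C3 unit is a styrene flanked by the O1–C2 and C3–C4 bonds. C4 lies ortho/para to three ring A oxygens (O1 on C8a, O5, O7), so C8a–C4a–C4 can be written as a stabilised ortho-quinone methide.
- End game: the target comes from a 4-methoxyflavan by hydrolysis of the C4 ether, oxidation at C4, peri-demethylation at O5 and desilylation at O4'.
- Key disconnection: O1–C2 and C3–C4 together, back to 2-hydroxy-4,5,6-trimethoxy-3-prenylbenzaldehyde (reacting as its 4-methoxy quinone methide) and 4-(tert-butyldimethylsilyloxy)styrene, with a chiral N-triflylphosphoramide setting C2.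
- The aldehyde comes from 3,4,5-trimethoxyphenol by ortho C-prenylation and ortho formylation; the styrene comes from 4-acetoxystyrene.
- Ring order: rings A and B are bought as arenes; ring C is the only ring formed (step 5).

Key step: step 5

Assumption: the sense of induction of the chiral acid cannot be assigned in advance; the catalyst enantiomer that gives the 2S series is chosen by trial.

**Step 1**
Reactants: 1 3,4,5-trimethoxyphenol; 2 prenyl bromide
Product: 3 3,4,5-trimethoxy-2-(3-methylbut-2-en-1-yl)phenol
Conditions: NaH (1.1 equiv), toluene, 0 °C → rt; then 2 (0.9 equiv), rt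
Reagents that add atoms: none
Why: Ortho C-alkylation of a phenoxide, in which the tight sodium ion pair in toluene shields oxygen and delivers the allylic bromide to one of the two equivalent ortho carbons before the dienone tautomerises to the phenol; the O-prenyl ether and the 2,6-diprenyl phenol are expected minor products to be removed by chromatography.

**Step 2**
Reactants: 3 3,4,5-trimethoxy-2-(3-methylbut-2-en-1-yl)phenol
Product: 4 2-hydroxy-4,5,6-trimethoxy-3-(3-methylbut-2-en-1-yl)benzaldehyde
Conditions: MgCl2, Et3N, (CH2O)n, MeCN, reflux; dilute HCl work-up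
Reagents that add atoms: paraformaldehyde (formaldehyde), C=O
Why: Magnesium-mediated ortho-formylation (Casnati–Skattebøl), in which the magnesium phenoxide directs formaldehyde to the single free ortho position and a second formaldehyde oxidises the benzylic alkoxide by hydride transfer, the basic medium leaving the prenyl group and the methyl ethers untouched.

**Step 3**
Reactants: 5 4-acetoxystyrene
Product: 6 4-vinylphenol
Conditions: K2CO3 (cat.), MeOH, 0 °C; AcOH quench; used at once
Reagents that add atoms: none
Why: Base-catalysed methanolysis of an aryl acetate, with the product kept cold and carried on immediately because it polymerises on standing.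

**Step 4**
Reactants: 6 4-vinylphenol
Product: 7 4-(tert-butyldimethylsilyloxy)styrene
Conditions: TBSCl, imidazole, CH2Cl2, 0 °C → rt
Reagents that add atoms: tert-butyldimethylsilyl chloride, CC(C)(C)[Si](C)(C)Cl
Why: Standard silylation of a phenol, giving a storable, electron-rich styrene whose aryl silyl ether should tolerate the acid of step 5.

**Step 5**
Reactants: 4 2-hydroxy-4,5,6-trimethoxy-3-(3-methylbut-2-en-1-yl)benzaldehyde; 7 4-(tert-butyldimethylsilyloxy)styrene
Product: 10 (2S,4S)-4,5,6,7-tetramethoxy-8-(3-methylbut-2-en-1-yl)-2-[4-(tert-butyldimethylsilyloxy)phenyl]chromane (2,4-cis-4-methoxyflavan), via dimethyl acetal 8 (not isolated), via protonated quinone methide 9 (not isolated)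
Conditions: HC(OMe)3 (1.5 equiv), 3,3'-bis(2,4,6-triisopropylphenyl)-1,1'-binaphthyl-2,2'-diyl N-triflylphosphoramide (10 mol%, the antipode that leads to the 2S series), 5 Å MS, toluene, 0 °C; then 7 (2 equiv) added slowly at −30 °C; Et3N quench
Reagents that add atoms: trimethyl orthoformate, COC(OC)OC
Why: Proposed new method: the chiral acid converts 4 and the orthoformate into acetal 8 and ionises it to the aryl methoxycarbenium ion 9, which is the O-protonated 4-methoxy ortho-quinone methide and stays paired with the phosphoramide anion through the hydrogen bond of the C8a hydroxyl; the CH2 terminus of 7 adds to C4 (bond C3–C4) and the 4-silyloxybenzylic cation so formed is captured by the phenol oxygen (bond O1–C2), an asynchronous inverse-demand hetero-Diels–Alder reaction. The closest known reaction types are the chiral N-triflylphosphoramide-catalysed (4+2) cycloadditions of ortho-quinone methides from ortho-hydroxybenzylic alcohols with styrenes, which give 2,4-diarylchromans, and the achiral acid-promoted union of salicylaldehydes, trimethyl orthoformate and styrenes to 2,4-cis-4-methoxyflavans; new is anion control over a 4-alkoxy quinone methide made from an aldehyde acetal. Ring C is the only ring closed, in a (4+2) mode across O1=C8a–C4a=C4 whose second bond is a 6-exo-trig capture of the C2 cation by O1 through a half-chair with aryl and methoxy pseudo-equatorial, hence 2,4-cis. C4 is set by the face of the carbenium ion left open by the bound anion and C2 follows from C4 through the cis closure, so 2S (the only centre that survives) is secured only if both face selection and cis selectivity are high, because a trans adduct formed on the same face would carry 2R. Regiochemistry (aryl on C2) rests on the 4-silyloxy group, which makes the styrene terminus the nucleophile and stabilises the C2 cation, while the O5, O7 and O1 donors make ionisation at C4 easy. Chemoselectivity over the prenyl alkene and over acid cyclisation of the ortho-prenyl phenol to a chroman rests on the higher nucleophilicity of the donor styrene, the low temperature and the modest acidity of the ion-paired catalyst.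

**Step 6**
Reactants: 10 (2S,4S)-4,5,6,7-tetramethoxy-8-(3-methylbut-2-en-1-yl)-2-[4-(tert-butyldimethylsilyloxy)phenyl]chromane
Product: 11 (2S,4RS)-5,6,7-trimethoxy-8-(3-methylbut-2-en-1-yl)-2-[4-(tert-butyldimethylsilyloxy)phenyl]chroman-4-ol (C4 epimers, used crude)
Conditions: TsOH·H2O (5 mol%), THF/H2O (4:1), 0 °C → rt; NaHCO3 quench
Reagents that add atoms: water, O
Why: SN1 solvolysis of a benzylic methyl ether whose cation is stabilised by O5, O7 and O1, so that dilute aqueous acid should exchange methoxy for hydroxyl without touching the aryl silyl ether, the prenyl group or C2, and either C4 epimer is acceptable because C4 is oxidised next.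

**Step 7**
Reactants: 11 (2S,4RS)-5,6,7-trimethoxy-8-(3-methylbut-2-en-1-yl)-2-[4-(tert-butyldimethylsilyloxy)phenyl]chroman-4-ol
Product: 12 (2S)-5,6,7-trimethoxy-8-(3-methylbut-2-en-1-yl)-2-[4-(tert-butyldimethylsilyloxy)phenyl]chroman-4-one
Conditions: nPr4N[RuO4] (5 mol%), NMO, 4 Å MS, CH2Cl2, rt
Reagents that add atoms: none
Why: Ley–Griffith oxidation of a secondary benzylic alcohol under neutral conditions, which avoids ionisation at C4, leaves the alkene, the electron-rich ring and C2 alone, and removes the C4 stereocentre.

**Step 8**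
Reactants: 12 (2S)-5,6,7-trimethoxy-8-(3-methylbut-2-en-1-yl)-2-[4-(tert-butyldimethylsilyloxy)phenyl]chroman-4-one
Product: 13 (2S)-5-hydroxy-6,7-dimethoxy-8-(3-methylbut-2-en-1-yl)-2-[4-(tert-butyldimethylsilyloxy)phenyl]chroman-4-one
Conditions: MgI2·OEt2 (2.5 equiv), toluene/Et2O, 60 °C; then cold 0.5 M HCl
Reagents that add atoms: none
Why: Chelation-controlled demethylation, in which magnesium bridges the C4 carbonyl and O5 and iodide removes only the peri methyl group, a known selectivity for 5-methoxyflavanones that spares the 6- and 7-methyl ethers, the prenyl group and the aryl silyl ether, the retained silyl ether keeping ring B a weak donor so that the O1–C2 bond is not prone to ionise.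

**Step 9**
Reactants: 13 (2S)-5-hydroxy-6,7-dimethoxy-8-(3-methylbut-2-en-1-yl)-2-[4-(tert-butyldimethylsilyloxy)phenyl]chroman-4-one
Product: 14 (2S)-5-hydroxy-2-(4-hydroxyphenyl)-6,7-dimethoxy-8-(3-methylbut-2-en-1-yl)chroman-4-one (CNP0104932.1)
Conditions: Bu4NF/AcOH (1:1), THF, 0 °C
Reagents that add atoms: none
Why: Fluoride cleavage of an aryl silyl ether, buffered with acetic acid so that no phenoxide forms and the flavanone cannot open to the chalcone, which would racemise C2 or let ring C reclose through O5.

**Compound list**
1 | 3,4,5-trimethoxyphenol | COc1cc(O)cc(OC)c1OC | starting material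
2 | prenyl bromide (1-bromo-3-methylbut-2-ene) | CC(C)=CCBr | starting material
3 | 3,4,5-trimethoxy-2-(3-methylbut-2-en-1-yl)phenol | COc1cc(O)c(CC=C(C)C)c(OC)c1OC | intermediate
4 | 2-hydroxy-4,5,6-trimethoxy-3-(3-methylbut-2-en-1-yl)benzaldehyde | COc1c(OC)c(C=O)c(O)c(CC=C(C)C)c1OC | intermediate
5 | 4-acetoxystyrene | CC(=O)Oc1ccc(C=C)cc1 | starting material
6 | 4-vinylphenol | C=Cc1ccc(O)cc1 | intermediate
7 | 4-(tert-butyldimethylsilyloxy)styrene | C=Cc1ccc(O[Si](C)(C)C(C)(C)C)cc1 | intermediate
8 | 2-(dimethoxymethyl)-3,4,5-trimethoxy-6-(3-methylbut-2-en-1-yl)phenol (dimethyl acetal of 4, not isolated) | COC(OC)c1c(O)c(CC=C(C)C)c(OC)c(OC)c1OC | intermediate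
9 | O-protonated 4-methoxy ortho-quinone methide: [2-hydroxy-4,5,6-trimethoxy-3-(3-methylbut-2-en-1-yl)phenyl]methylidene(methyl)oxonium, ion pair with the phosphoramide anion (not isolated) | C[O+]=Cc1c(O)c(CC=C(C)C)c(OC)c(OC)c1OC | intermediate
10 | (2S,4S)-4,5,6,7-tetramethoxy-8-(3-methylbut-2-en-1-yl)-2-[4-(tert-butyldimethylsilyloxy)phenyl]chromane (2,4-cis) | COc1c(OC)c2c(c(CC=C(C)C)c1OC)O[C@H](c1ccc(O[Si](C)(C)C(C)(C)C)cc1)C[C@@H]2OC | intermediate
11 | (2S,4RS)-5,6,7-trimethoxy-8-(3-methylbut-2-en-1-yl)-2-[4-(tert-butyldimethylsilyloxy)phenyl]chroman-4-ol (C4 epimers) | COc1c(OC)c2c(c(CC=C(C)C)c1OC)O[C@H](c1ccc(O[Si](C)(C)C(C)(C)C)cc1)CC2O | intermediate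
12 | (2S)-5,6,7-trimethoxy-8-(3-methylbut-2-en-1-yl)-2-[4-(tert-butyldimethylsilyloxy)phenyl]chroman-4-one | COc1c(OC)c2c(c(CC=C(C)C)c1OC)O[C@H](c1ccc(O[Si](C)(C)C(C)(C)C)cc1)CC2=O | intermediate
13 | (2S)-5-hydroxy-6,7-dimethoxy-8-(3-methylbut-2-en-1-yl)-2-[4-(tert-butyldimethylsilyloxy)phenyl]chroman-4-one | COc1c(O)c2c(c(CC=C(C)C)c1OC)O[C@H](c1ccc(O[Si](C)(C)C(C)(C)C)cc1)CC2=O | intermediate
14 | (2S)-5-hydroxy-2-(4-hydroxyphenyl)-6,7-dimethoxy-8-(3-methylbut-2-en-1-yl)chroman-4-one | COc1c(O)c2c(c(CC=C(C)C)c1OC)O[C@H](c1ccc(O)cc1)CC2=O | target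

**Step count**
Total: 9 steps. Longest linear sequence: 7 steps (steps 1, 2, 5, 6, 7, 8, 9 from 3,4,5-trimethoxyphenol; the styrene branch, steps 3, 4, 5–9, is equally long).

**Steps most likely to fail**

1. Step 5 (proposed new method). Several things may go wrong:
   - The delocalised cation is held to the chiral anion by a single hydrogen bond, so facial selectivity may be poor.
   - Incomplete cis selectivity would turn into erosion at C2 once C4 is erased.
   - The acid may cyclise the ortho-prenyl phenol to a chroman or oligomerise the styrene.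
   - The strongly stabilised cation may add only slowly.

   The fallback sets C2 by known chemistry and sets out from 4. Addition of MeMgBr (THF, 0 °C) should give 1-[2-hydroxy-4,5,6-trimethoxy-3-(3-methylbut-2-en-1-yl)phenyl]ethanol F1. MnO2 in CH2Cl2 should oxidise it to 1-[2-hydroxy-4,5,6-trimethoxy-3-(3-methylbut-2-en-1-yl)phenyl]ethanone F2. Condensation with N,N-dimethylformamide dimethyl acetal (toluene, 90 °C) should give (E)-3-(dimethylamino)-1-[2-hydroxy-4,5,6-trimethoxy-3-(3-methylbut-2-en-1-yl)phenyl]prop-2-en-1-one F3. Brief treatment with dilute HCl in CH2Cl2 should close it to 5,6,7-trimethoxy-8-(3-methylbut-2-en-1-yl)chromen-4-one F4. Asymmetric conjugate addition of commercial 4-(tert-butyldimethylsilyloxy)phenylboronic acid (Pd(OCOCF3)2, chiral tert-butyl pyridine–oxazoline ligand of the enantiomer that delivers 2S, NH4PF6, water, ClCH2CH2Cl, 60 °C) then returns to the route at 12.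

2. Step 1. O-alkylation and a second C-alkylation may compete with the wanted mono ortho C-prenylation. The fallback sets out from 1 and builds the C–C bond by a sigmatropic shift. Alkylation with 3-chloro-3-methylbut-1-yne (K2CO3, KI, CuI cat., acetone, reflux) should give 1,2,3-trimethoxy-5-(2-methylbut-3-yn-2-yloxy)benzene F5. Semi-hydrogenation (H2, Pd/CaCO3 poisoned with Pb(OAc)2, quinoline, EtOAc) should give 1,2,3-trimethoxy-5-(2-methylbut-3-en-2-yloxy)benzene F6. An aromatic Claisen rearrangement (xylene, about 130 °C) moves the allyl unit, with transposition, to the ortho carbon and returns to the route at 3.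

3. Step 6. The ionised C4 centre may lose H3 to give the flav-3-ene, or be captured by other nucleophiles, and the sensitive benzylic alcohol may decompose on silica. The fallback sets out from 10 and avoids acid and the free alcohol. DDQ in CH2Cl2/pH 7 buffer at 0 °C should abstract hydride from C4, the most hydridic C–H, and hydrolysis of the resulting oxocarbenium ion gives the ketone directly. It returns to the route at 12, skipping 11 and step 7, and makes no new compound (F0).

**Further compounds**
F1 | step 5 | 1-[2-hydroxy-4,5,6-trimethoxy-3-(3-methylbut-2-en-1-yl)phenyl]ethanol (racemic) | COc1c(OC)c(C(C)O)c(O)c(CC=C(C)C)c1OC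
F2 | step 5 | 1-[2-hydroxy-4,5,6-trimethoxy-3-(3-methylbut-2-en-1-yl)phenyl]ethanone | COc1c(OC)c(C(C)=O)c(O)c(CC=C(C)C)c1OC
F3 | step 5 | (E)-3-(dimethylamino)-1-[2-hydroxy-4,5,6-trimethoxy-3-(3-methylbut-2-en-1-yl)phenyl]prop-2-en-1-one | COc1c(OC)c(C(=O)/C=C/N(C)C)c(O)c(CC=C(C)C)c1OC
F4 | step 5 | 5,6,7-trimethoxy-8-(3-methylbut-2-en-1-yl)chromen-4-one | COc1c(OC)c2c(c(CC=C(C)C)c1OC)OC=CC2=O
F5 | step 1 | 1,2,3-trimethoxy-5-(2-methylbut-3-yn-2-yloxy)benzene | COc1cc(OC(C)(C)C#C)cc(OC)c1OC
F6 | step 1 | 1,2,3-trimethoxy-5-(2-methylbut-3-en-2-yloxy)benzene | COc1cc(OC(C)(C)C=C)cc(OC)c1OC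
F0 | step 6 | none | none
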